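You cannot lay the gamma and beta runs on one percent curve, although gamma is charged with 0.67 M and beta with 1.5 M on the same feed and the same gas.

in all of them: gas phase 140 mM (held)

| flask | starting material | remark | time |
|---|---|---|---|
| gamma | 0.67 M (fed, over 50 min) | run made earlier; the fed solution adds 0.20 times the starting volume |  |
| beta | 1.5 M (fed, over 50 min) | run made earlier; the fed solution adds 0.20 times the starting volume |  |
| flask | 1.0 M (fed, over 50 min) | the fed solution adds 0.20 times the starting volume | 2.5 h |

| run | time / min | target / % |
|---|---|---|
| gamma | 25.0 | 10 |
| gamma | 30.0 | 10 |
| gamma | 40.0 | 15 |
| gamma | 50.0 | 20 |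
| gamma | 60.0 | 19 |
| gamma | 80.0 | 20 |
| gamma | 90.0 | 28 |
| beta | 25.0 | 5 |
| beta | 30.0 | 8 |
| beta | 40.0 | 12 |
| beta | 50.0 | 14 |
| beta | 60.0 | 15 |
| beta | 80.0 | 17 |
| beta | 90.0 | 17 |

(scatter of a reading: 2 percentage points)

- charges are per starting volume, the dose included; the dosed solution carries all of it
- the numbers in the tables scatter with a standard deviation of 2 percentage points
- at the start none of the gas phase is in solution
- percentages count the whole charge, also what has not yet gone in

1. the best time, 2.5 h at the latest, for target
2. the amount of target, in percent of the starting material charged, at that time

1. Suppose every step were pseudo-first-order in the dosed species, with equal gas in solution. Percent would then not depend on the charge c. Yet the level Y, the mean of the readings from the end of the feed on, is 21.8% for gamma and 15.8% for beta. Gamma stands higher by 6 percentage points, with a scatter of 2 points on one reading.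

2. So in these two runs the higher charge reads lower in percent. Take the line Y = H/(1 + c/c*), with H its head value. The competition charge c* is the charge at which this line stands at H/2; through the two levels it is 1.51 M, which gives H = 31.4%.

3. Now draw the flask, charged with 1.0 M. You start flat, with nothing fed and no gas in solution, and the curve steepens during the feed. The line puts the level of this flask at 18.9%. At the end of the feed, 50 min, the two runs together read 90.7% of their levels, so the knee lies near 17.1%. The readings stop at 90.0 min, so I commit to the level and not to a time.

4. The forecast gives 20% at 2.5 h, above my level: “I therefore expect no interior maximum”.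

The flask peaks at 1.63 h with 22.5%, and by 2.50 h its target is down to 20.1%.

    gas phase ⇌ dissolved gas, rate k1*(csat - [dissolved gas]) (kL = 0.164 /min)
    starting material + dissolved gas → target (k = 0.126 /M/min)
    dissolved gas + target → over-reacted product (k = 0.0640 /M/min)
    starting material ⇌ dormant form (K = 1.04, k = 0.00964 /min)
    target → over-reaction product (k = 2.18 × 10⁻⁵ /min)
    starting material + target → side product (k = 0.0322 /M/min)

Put this peak into the line with c* = 1.51 M, and H becomes 37.5%. A neighbouring flask, alike but charged with 0.40 M, then comes out at 29.6%, and its own best is 30.9%.

The readings come from a simulation from invented constants.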